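The hindered C8–C6'' biaryl bond is never made between two arenes. Instead, ring A of the apigenin half is grown on acacetin. The route exploits the substitution of that ring (C4a''–C8a''). Its biaryl carbon C6'' lies between O5'' and O7'', and the ring oxygen O1'' sits on C8a'', para to C6''. A 2-aryl-1,1,3-trioxygenated butadiene and a β-bromo ynone fit this pattern atom for atom. Their Diels–Alder reaction with aromatisation forms C8''–C8a'' and C5''–C4a'' at once. It places acetyl on C4a'', bromine (placeholder for O1'') on C8a'' and both phenols. The precursor is 5,7-di-O-benzylacacetin carrying a 1-methoxy-1,3-bis(trimethylsilyloxy)buta-1,3-dien-2-yl group at C8.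

Key step: step 7

Remark: the SMILES defines no configuration for the C8–C6'' axis, so the target is made racemic with respect to that axis; unprimed and singly primed locants refer to the acacetin unit, doubly and triply primed ones to the apigenin unit.

Step 1
Reactants: 1 acacetin
Product: 2 5,7-di-O-benzylacacetin
Conditions: BnBr (3 equiv), K2CO3 (4 equiv), DMF, 80 °C
Reagents that add atoms: benzyl bromide, BrCc1ccccc1
Why: Williamson ether synthesis: excess benzyl bromide and carbonate in hot DMF alkylate the acidic 7-OH first and then the chelated 5-OH, while the 4'-methyl ether and the pyranone are inert.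

Step 2
Reactants: 2 5,7-di-O-benzylacacetin
Product: 3 8-iodo-5,7-di-O-benzylacacetin
Conditions: NIS (1.05 equiv), CF3CO2H (cat.), MeCN–CH2Cl2, 0 °C → rt, dark
Reagents that add atoms: N-iodosuccinimide, O=C1CCC(=O)N1I
Why: Electrophilic aromatic iodination: once both A-ring oxygens are alkylated, 5,7-dialkoxyflavones are halogenated at C8, because C6 is shielded by two flanking benzyloxy groups and both the anisyl ring and C3 are deactivated by conjugation with the carbonyl.

Step 3
Reactants: 3 8-iodo-5,7-di-O-benzylacacetin; 4 methyl bromoacetate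
Product: 6 methyl 2-[5,7-bis(benzyloxy)-2-(4-methoxyphenyl)-4-oxochromen-8-yl]acetate, via Reformatsky reagent 5 (not isolated)
Conditions: 4, Zn dust (Me3SiCl-activated), THF, 40 °C; then 3, Pd2(dba)3 (2.5 mol %), XPhos (10 mol %), THF, 65 °C
Reagents that add atoms: zinc, [Zn] (held only in 5)
Why: Negishi-type cross-coupling of a Reformatsky reagent (palladium-catalysed α-arylation of a zinc ester enolate): the nearly neutral zinc enolate spares the flavone carbonyl and the benzyl ethers, the bulky biarylphosphine on zerovalent palladium suits a di-ortho-substituted aryl iodide, and the future biaryl bond is thus made as a far less congested sp2–sp3 bond.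

Step 4
Reactants: 6 methyl 2-[5,7-bis(benzyloxy)-2-(4-methoxyphenyl)-4-oxochromen-8-yl]acetate
Product: 9 methyl 2-[5,7-bis(benzyloxy)-2-(4-methoxyphenyl)-4-oxochromen-8-yl]-3-oxobutanoate (racemic), via ester enolate 7 (not isolated), via keto ester enolate 8 (not isolated)
Conditions: LiN(SiMe3)2 (2.2 equiv), THF, −78 °C; AcCl (1.1 equiv), −78 → 0 °C; AcOH quench
Reagents that add atoms: acetyl chloride, CC(=O)Cl; lithium hexamethyldisilazide, [Li]N([Si](C)(C)C)[Si](C)(C)C (lithium held only in 7 and 8)
Why: Crossed Claisen-type C-acylation of a preformed lithium ester enolate with an acid chloride: the benzylic ester protons are by far the most acidic in 6, the second equivalent of base stores the product as enolate 8 and so stops further acylation, and the new α-stereocentre is racemic, enolisable and erased in step 5.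

Step 5
Reactants: 9 methyl 2-[5,7-bis(benzyloxy)-2-(4-methoxyphenyl)-4-oxochromen-8-yl]-3-oxobutanoate
Product: 11 5,7-bis(benzyloxy)-8-[1-methoxy-1,3-bis(trimethylsilyloxy)buta-1,3-dien-2-yl]-2-(4-methoxyphenyl)chromen-4-one, via silyl enol ether 10 (not isolated)
Conditions: Me3SiOTf (2.3 equiv), Et3N (3.5 equiv), toluene, 0 °C → rt; salt layer removed under argon, concentrated, used crude
Reagents that add atoms: trimethylsilyl triflate, C[Si](C)(C)OS(=O)(=O)C(F)(F)F
Why: Soft enolisation with silyl triflate and a tertiary amine, the one-flask route from β-keto esters to 1-alkoxy-1,3-bis(silyloxy)butadienes: the enol oxygen is silylated first (10), silylation of the ester carbonyl then acidifies the γ-methyl group for deprotonation by Et3N, no strong base touches the flavone, and either ketene acetal geometry serves because that carbon ends up aromatic.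

Step 6
Reactants: 12 but-3-yn-2-one
Product: 13 4-bromobut-3-yn-2-one
Conditions: NBS (1.1 equiv), AgNO3 (10 mol %), acetone, rt, dark
Reagents that add atoms: N-bromosuccinimide, O=C1CCC(=O)N1Br
Why: Silver-catalysed electrophilic bromination of a terminal alkyne through its silver acetylide, the standard access to 1-bromoalkynes, which tolerates the ketone.

Step 7
Reactants: 11 5,7-bis(benzyloxy)-8-[1-methoxy-1,3-bis(trimethylsilyloxy)buta-1,3-dien-2-yl]-2-(4-methoxyphenyl)chromen-4-one; 13 4-bromobut-3-yn-2-one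
Product: 16 8-(3-acetyl-4-bromo-2,6-dihydroxyphenyl)-5,7-di-O-benzylacacetin, via cycloadduct 14 (not isolated), via monosilyl ether 15 (not isolated)
Conditions: 13 (1.5 equiv), toluene, 0 → 60 °C, dark; then 1 M HCl, THF, rt
Reagents that add atoms: none
Why: A thermal normal-electron-demand [4+2] cycloaddition joins the CH2 terminus of 11, which carries the largest HOMO coefficient (future C8''), to the bromine-bearing β-carbon of 13 (future C8a'') and the ketene acetal carbon (future C5'') to the acetyl-bearing α-carbon (future C4a''), giving cyclohexa-1,4-diene 14. The doubly oxygenated sp3 carbon of 14 then expels methoxytrimethylsilane, the dienone so formed tautomerises to the chelated phenol 15, and dilute acid removes the last silyl group. The closest known reaction type is the Diels–Alder/aromatisation of 1-alkoxy-1,3-bis(silyloxy)butadienes with acetylenic ketones and esters to give resorcinols, and 3-bromopropynoyl compounds are established dienophiles; the aryl group on C2 of the diene and the bromine on the ynone are added substituents on these known partners. The single ring formed, ring A of the apigenin unit, is closed by intermolecular [4+2] annulation (four carbons from 11, two from 13) with both σ-bonds made in one operation; the only sp3 stereocentre, in 14, is lost on aromatisation and the new biaryl axis arises racemic. The step needs regioselectivity, secured by the matched polarisation of the partners (three oxygen donors pushing towards the CH2 terminus, the acetyl group pulling from the β-carbon), and chemoselectivity for ring closure over addition–elimination at C–Br, favoured by an apolar solvent and the absence of Lewis acid. The linear alkyne approaches C1 and C4 of the diene far from the perpendicular flavonyl group on C2, so the bulk that would cripple a direct biaryl coupling is hardly felt.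

Step 8
Reactants: 16 8-(3-acetyl-4-bromo-2,6-dihydroxyphenyl)-5,7-di-O-benzylacacetin
Product: 17 8-[3-acetyl-2,6-bis(benzyloxy)-4-bromophenyl]-5,7-di-O-benzylacacetin
Conditions: BnBr (3 equiv), K2CO3 (4 equiv), DMF, 70 °C
Reagents that add atoms: benzyl bromide, BrCc1ccccc1
Why: Williamson ether synthesis: both phenoxides are benzylated in hot DMF, which masks O5'' so that the later pyranone closure can only use C8a'', and carbonate is too weak to enolise the methyl ketone to a harmful extent.

Step 9
Reactants: 17 8-[3-acetyl-2,6-bis(benzyloxy)-4-bromophenyl]-5,7-di-O-benzylacacetin; 18 4-(benzyloxy)benzoyl chloride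
Product: 21 1-{2,4-bis(benzyloxy)-3-[5,7-bis(benzyloxy)-2-(4-methoxyphenyl)-4-oxochromen-8-yl]-6-bromophenyl}-3-[4-(benzyloxy)phenyl]propane-1,3-dione, via ketone enolate 19 (not isolated), via lithium diketonate 20 (not isolated)
Conditions: LiN(SiMe3)2 (2.5 equiv), THF, −78 °C; 18 (1.1 equiv), −78 → 0 °C; AcOH quench
Reagents that add atoms: lithium hexamethyldisilazide, [Li]N([Si](C)(C)C)[Si](C)(C)C (lithium held only in 19 and 20)
Why: Crossed Claisen-type C-aroylation of the lithium enolate of a methyl ketone with an aroyl chloride, the usual entry to 1,3-diaryl-1,3-diketones in flavone synthesis: the acetyl CH3 holds the only acidic protons, excess base converts the product into the unreactive chelate 20, and the aryl bromide is inert to the amide base at low temperature.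

Step 10
Reactants: 21 the 1,3-diketone of step 9
Product: 22 5,7,5'',7'',4'''-penta-O-benzyl derivative of the target (8,6''-biflavone)
Conditions: CuI (10 mol %), 1,10-phenanthroline (20 mol %), K2CO3 (2 equiv), DMF, 100 °C
Reagents that add atoms: none
Why: Intramolecular Ullmann-type O-arylation of a 1-(2-bromoaryl)-1,3-diketone, a known flavone synthesis: the enolate oxygen of the distal carbonyl displaces the bromide, which is activated by the ortho acyl group, through a six-membered transition state, while C-arylation is geometrically impossible and O5'' is blocked.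

Step 11
Reactants: 22 penta-O-benzyl biflavone
Product: 23 target, 8-(apigenin-6-yl)acacetin
Conditions: H2 (1 atm), Pd/C (10 wt %), THF–MeOH, rt
Reagents that add atoms: none
Why: Catalytic hydrogenolysis of the five benzyl aryl ethers over Pd/C at one atmosphere, under which the methyl ether and the conjugated C2=C3 bonds of both flavones persist if the reaction is stopped when hydrogen uptake ends.

Compound list
1 | acacetin, 5,7-dihydroxy-2-(4-methoxyphenyl)chromen-4-one | COc1ccc(-c2cc(=O)c3c(O)cc(O)cc3o2)cc1 | starting material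
2 | 5,7-di-O-benzylacacetin | COc1ccc(-c2cc(=O)c3c(OCc4ccccc4)cc(OCc4ccccc4)cc3o2)cc1 | intermediate
3 | 8-iodo-5,7-di-O-benzylacacetin | COc1ccc(-c2cc(=O)c3c(OCc4ccccc4)cc(OCc4ccccc4)c(I)c3o2)cc1 | intermediate
4 | methyl bromoacetate | COC(=O)CBr | starting material
5 | bromo(2-methoxy-2-oxoethyl)zinc, Reformatsky reagent | COC(=O)C[Zn]Br | intermediate (not isolated)
6 | methyl 2-[5,7-bis(benzyloxy)-2-(4-methoxyphenyl)-4-oxochromen-8-yl]acetate | COc1ccc(-c2cc(=O)c3c(OCc4ccccc4)cc(OCc4ccccc4)c(CC(=O)OC)c3o2)cc1 | intermediate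
7 | lithium enolate of 6 (geometry undefined) | COc1ccc(-c2cc(=O)c3c(OCc4ccccc4)cc(OCc4ccccc4)c(C=C(OC)O[Li])c3o2)cc1 | intermediate (not isolated)
8 | lithium enolate of 9 (geometry undefined) | COc1ccc(-c2cc(=O)c3c(OCc4ccccc4)cc(OCc4ccccc4)c(C(C(=O)OC)=C(C)O[Li])c3o2)cc1 | intermediate (not isolated)
9 | methyl 2-[5,7-bis(benzyloxy)-2-(4-methoxyphenyl)-4-oxochromen-8-yl]-3-oxobutanoate (racemic, enolisable) | COc1ccc(-c2cc(=O)c3c(OCc4ccccc4)cc(OCc4ccccc4)c(C(C(C)=O)C(=O)OC)c3o2)cc1 | intermediate
10 | methyl 2-[5,7-bis(benzyloxy)-2-(4-methoxyphenyl)-4-oxochromen-8-yl]-3-(trimethylsilyloxy)but-2-enoate (geometry undefined) | COc1ccc(-c2cc(=O)c3c(OCc4ccccc4)cc(OCc4ccccc4)c(C(C(=O)OC)=C(C)O[Si](C)(C)C)c3o2)cc1 | intermediate (not isolated)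
11 | 5,7-bis(benzyloxy)-8-[1-methoxy-1,3-bis(trimethylsilyloxy)buta-1,3-dien-2-yl]-2-(4-methoxyphenyl)chromen-4-one (drawn 1E; geometry without consequence) | COc1ccc(-c2cc(=O)c3c(OCc4ccccc4)cc(OCc4ccccc4)c(/C(C(=C)O[Si](C)(C)C)=C(/OC)O[Si](C)(C)C)c3o2)cc1 | intermediate
12 | but-3-yn-2-one | CC(=O)C#C | starting material
13 | 4-bromobut-3-yn-2-one | CC(=O)C#CBr | intermediate
14 | 8-[5-acetyl-4-bromo-6-methoxy-2,6-bis(trimethylsilyloxy)cyclohexa-1,4-dien-1-yl]-5,7-di-O-benzylacacetin (racemic) | COc1ccc(-c2cc(=O)c3c(OCc4ccccc4)cc(OCc4ccccc4)c(C4=C(O[Si](C)(C)C)CC(Br)=C(C(C)=O)C4(OC)O[Si](C)(C)C)c3o2)cc1 | intermediate (not isolated)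
15 | 8-[3-acetyl-4-bromo-2-hydroxy-6-(trimethylsilyloxy)phenyl]-5,7-di-O-benzylacacetin | COc1ccc(-c2cc(=O)c3c(OCc4ccccc4)cc(OCc4ccccc4)c(-c4c(O[Si](C)(C)C)cc(Br)c(C(C)=O)c4O)c3o2)cc1 | intermediate (not isolated)
16 | 8-(3-acetyl-4-bromo-2,6-dihydroxyphenyl)-5,7-di-O-benzylacacetin | COc1ccc(-c2cc(=O)c3c(OCc4ccccc4)cc(OCc4ccccc4)c(-c4c(O)cc(Br)c(C(C)=O)c4O)c3o2)cc1 | intermediate
17 | 8-[3-acetyl-2,6-bis(benzyloxy)-4-bromophenyl]-5,7-di-O-benzylacacetin | COc1ccc(-c2cc(=O)c3c(OCc4ccccc4)cc(OCc4ccccc4)c(-c4c(OCc5ccccc5)cc(Br)c(C(C)=O)c4OCc4ccccc4)c3o2)cc1 | intermediate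
18 | 4-(benzyloxy)benzoyl chloride | O=C(Cl)c1ccc(OCc2ccccc2)cc1 | starting material
19 | lithium enolate of 17 | COc1ccc(-c2cc(=O)c3c(OCc4ccccc4)cc(OCc4ccccc4)c(-c4c(OCc5ccccc5)cc(Br)c(C(=C)O[Li])c4OCc4ccccc4)c3o2)cc1 | intermediate (not isolated)
20 | lithium diketonate of 21 (geometry undefined) | COc1ccc(-c2cc(=O)c3c(OCc4ccccc4)cc(OCc4ccccc4)c(-c4c(OCc5ccccc5)cc(Br)c(C(=O)C=C(O[Li])c5ccc(OCc6ccccc6)cc5)c4OCc4ccccc4)c3o2)cc1 | intermediate (not isolated)
21 | 1-{2,4-bis(benzyloxy)-3-[5,7-bis(benzyloxy)-2-(4-methoxyphenyl)-4-oxochromen-8-yl]-6-bromophenyl}-3-[4-(benzyloxy)phenyl]propane-1,3-dione | COc1ccc(-c2cc(=O)c3c(OCc4ccccc4)cc(OCc4ccccc4)c(-c4c(OCc5ccccc5)cc(Br)c(C(=O)CC(=O)c5ccc(OCc6ccccc6)cc5)c4OCc4ccccc4)c3o2)cc1 | intermediate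
22 | 5,7,5'',7'',4'''-penta-O-benzyl-4'-O-methyl-8,6''-biapigenin | COc1ccc(-c2cc(=O)c3c(OCc4ccccc4)cc(OCc4ccccc4)c(-c4c(OCc5ccccc5)cc5oc(-c6ccc(OCc7ccccc7)cc6)cc(=O)c5c4OCc4ccccc4)c3o2)cc1 | intermediate
23 | 8-(apigenin-6-yl)acacetin, CNP0310322.0 (axis racemic) | COc1ccc(-c2cc(=O)c3c(O)cc(O)c(-c4c(O)cc5oc(-c6ccc(O)cc6)cc(=O)c5c4O)c3o2)cc1 | target

Total step count: 11. Longest linear sequence: 10 steps (steps 1–5 and 7–11 from acacetin); step 6 is a one-step side branch.

Steps most likely to fail

Step 7.
- What may go wrong: the diene terminus may add to the bromo ynone stepwise and bromide may be expelled before the ring closes. Alternatively, protodesilylation of the diene may outrun a cycloaddition slowed by the bulky group on C2.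
- Fallback approach: the annulation is given up, and the C8–C6'' bond is made by Suzuki–Miyaura coupling of two complete flavone halves. It sets out from 3 and commercial apigenin.
- Iodide partner: apigenin is benzylated at O7 and O4' (BnBr, 2.2 equiv, K2CO3, acetone, reflux) to give 7,4'-di-O-benzylapigenin F1. Iodination at C6 under the direction of the free 5-OH (benzyltrimethylammonium dichloroiodate, CaCO3, CH2Cl2–MeOH) gives 6-iodo-7,4'-di-O-benzylapigenin F2. Benzylation at O5 (BnBr, K2CO3, DMF, 80 °C) gives 6-iodo-5,7,4'-tri-O-benzylapigenin F3.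
- Boronate partner: Miyaura borylation of 3 (B2pin2, PdCl2(dppf), KOAc, dioxane, 90 °C) gives the 8-pinacolboronate of 5,7-di-O-benzylacacetin F4.
- Return to the route: coupling of F3 with F4 (Pd(OAc)2, SPhos, K3PO4, toluene–water, 100 °C) comes back at 22, ahead of step 11.

Step 5.
- What may go wrong: γ-enolisation may stay incomplete. The flavone carbonyl may capture silyl triflate and trigger self-condensation. The silyl groups may be lost by hydrolysis during isolation.
- Fallback approach: it sets out from 9 and replaces the bis(silyloxy) diene by a more robust 3-alkoxy-1-alkoxy-1-silyloxy diene, so that no silyl triflate is needed.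
- Diene: O-benzylation of 9 (BnBr, Cs2CO3, DMF, rt; the carbon terminus is blocked by the di-ortho-substituted aryl group) gives the methyl 3-(benzyloxy)-2-arylbut-2-enoate F5. γ-Deprotonation with in situ trapping (LiN(SiMe3)2, Me3SiCl, THF, −78 °C) gives the 3-benzyloxy-1-methoxy-1-(trimethylsilyloxy)buta-1,3-dien-2-yl flavone F6.
- Cycloaddition: reaction with 13 in toluene gives the cyclohexadiene adduct F7, which loses methoxytrimethylsilane to give 8-[3-acetyl-6-(benzyloxy)-4-bromo-2-hydroxyphenyl]-5,7-di-O-benzylacacetin F8.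
- Return to the route: benzylation of the remaining phenol under the conditions of step 8 comes back at 17.

Step 3.
- What may go wrong: transmetalation and reductive elimination at the di-ortho-substituted arylpalladium may be sluggish. Protodeiodination and self-condensation of the zinc enolate would then take over.
- Fallback approach: it sets out from 3 and brings in the two-carbon unit as an allyl group that is then degraded.
- Sequence: Stille coupling with allyltributylstannane (Pd(PPh3)4, DMF, 90 °C) gives 8-allyl-5,7-di-O-benzylacacetin F9. Lemieux–Johnson cleavage (OsO4 cat., NaIO4, 2,6-lutidine, dioxane–water) gives the 8-(2-oxoethyl) flavone F10. Pinnick oxidation (NaClO2, NaH2PO4, 2-methylbut-2-ene, t-BuOH–water) gives the flavon-8-ylacetic acid F11.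
- Return to the route: esterification (MeI, K2CO3, DMF) comes back at 6.

Further compounds
F1 | step 7 | 7,4'-di-O-benzylapigenin | O=c1cc(-c2ccc(OCc3ccccc3)cc2)oc2cc(OCc3ccccc3)cc(O)c12
F2 | step 7 | 6-iodo-7,4'-di-O-benzylapigenin | O=c1cc(-c2ccc(OCc3ccccc3)cc2)oc2cc(OCc3ccccc3)c(I)c(O)c12
F3 | step 7 | 6-iodo-5,7,4'-tri-O-benzylapigenin | O=c1cc(-c2ccc(OCc3ccccc3)cc2)oc2cc(OCc3ccccc3)c(I)c(OCc3ccccc3)c12
F4 | step 7 | 5,7-bis(benzyloxy)-2-(4-methoxyphenyl)-8-(4,4,5,5-tetramethyl-1,3,2-dioxaborolan-2-yl)chromen-4-one | COc1ccc(-c2cc(=O)c3c(OCc4ccccc4)cc(OCc4ccccc4)c(B4OC(C)(C)C(C)(C)O4)c3o2)cc1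
F5 | step 5 | methyl 3-(benzyloxy)-2-[5,7-bis(benzyloxy)-2-(4-methoxyphenyl)-4-oxochromen-8-yl]but-2-enoate (geometry undefined) | COc1ccc(-c2cc(=O)c3c(OCc4ccccc4)cc(OCc4ccccc4)c(C(C(=O)OC)=C(C)OCc4ccccc4)c3o2)cc1
F6 | step 5 | 5,7-bis(benzyloxy)-8-[3-(benzyloxy)-1-methoxy-1-(trimethylsilyloxy)buta-1,3-dien-2-yl]-2-(4-methoxyphenyl)chromen-4-one (geometry undefined) | COc1ccc(-c2cc(=O)c3c(OCc4ccccc4)cc(OCc4ccccc4)c(C(C(=C)OCc4ccccc4)=C(OC)O[Si](C)(C)C)c3o2)cc1
F7 | step 5 | 8-[5-acetyl-2-(benzyloxy)-4-bromo-6-methoxy-6-(trimethylsilyloxy)cyclohexa-1,4-dien-1-yl]-5,7-di-O-benzylacacetin (racemic) | COc1ccc(-c2cc(=O)c3c(OCc4ccccc4)cc(OCc4ccccc4)c(C4=C(OCc5ccccc5)CC(Br)=C(C(C)=O)C4(OC)O[Si](C)(C)C)c3o2)cc1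
F8 | step 5 | 8-[3-acetyl-6-(benzyloxy)-4-bromo-2-hydroxyphenyl]-5,7-di-O-benzylacacetin | COc1ccc(-c2cc(=O)c3c(OCc4ccccc4)cc(OCc4ccccc4)c(-c4c(OCc5ccccc5)cc(Br)c(C(C)=O)c4O)c3o2)cc1
F9 | step 3 | 8-allyl-5,7-di-O-benzylacacetin | COc1ccc(-c2cc(=O)c3c(OCc4ccccc4)cc(OCc4ccccc4)c(CC=C)c3o2)cc1
F10 | step 3 | 2-[5,7-bis(benzyloxy)-2-(4-methoxyphenyl)-4-oxochromen-8-yl]acetaldehyde | COc1ccc(-c2cc(=O)c3c(OCc4ccccc4)cc(OCc4ccccc4)c(CC=O)c3o2)cc1
F11 | step 3 | 2-[5,7-bis(benzyloxy)-2-(4-methoxyphenyl)-4-oxochromen-8-yl]acetic acid | COc1ccc(-c2cc(=O)c3c(OCc4ccccc4)cc(OCc4ccccc4)c(CC(=O)O)c3o2)cc1
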